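## The problem

Target 29 is a cyclopent-2-enone. With C1 as the ester carbon, the ring is C8H–C9(=O)–C10(Br)=C11H–C12. C12 is a tertiary carbinol carrying the (Z)-oct-2-enyl chain C13–C20. C8 carries the C1–C7 arm, which holds the C7 acetate, the Z-C5=C6 alkene and the methyl ester.

There are three contiguous stereocentres: (12S), (8R) and (7S). The arm on C8 is cis to the C12 oxygen and trans to the octenyl chain, and C7/C8 are anti in the aldol sense. C12 is fully substituted and must come from an enantiopure source. Once in place it can steer the face of C8, and a closed aldol transition state can tie C7 to C8.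

The β-acetoxy ketone is the most fragile group: it loses acetic acid by E1cB to give a cross-conjugated dienone. The C12 oxygen cannot leave the same way, since that would give a cyclopentadienone. The α-bromo enone is a Michael acceptor whose C–Br bond would not survive Pd and H2, and the two isolated Z-alkenes rule out electrophilic bromine.

The feature that invites the key step is that C9 and vinylic C10 are adjacent and C11 sits on C12. O=C9H–C8–C12–C11≡C10H is a pent-4-ynal, so the ring is a C9 aldehyde C–H bond added across an ethynyl group on C12. The same count gives a warning: any C5–C6 unsaturation on an arm at C8 is also 4,5 to C9 (through C8–C7), so the arm must be absent when the ring is closed.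

## Retrosynthesis

**29 ⇒ 28 ⇒ 27 (O–Si at C12, O–acyl at C7).** The acetate goes on late because the β-acetoxy ketone is the weakest point of the molecule. The silyl ether at C12 is kept to the last step so that acetylation of alcohol 27 to acetate 28 can only touch C7, and so that the final operation is a fluoride desilylation and not a basic one. The forward steps must acylate without E1cB elimination and desilylate without base.

**27 ⇒ 19 + 24 (C7–C8, aldol).** The neighbouring option is to carry the arm through the ring closure. It fails on chemoselectivity: a C5≡C6 alkyne, or its Z-alkene, is 4,5 to the C9 aldehyde exactly as C10≡C11 is, and an internal alkyl alkyne is the better-precedented hydroacylation partner. The arm is therefore joined to the finished ring. Bromo enone 19 can only enolise toward C8, because C12 has no hydrogen. Its cyclic enolate is necessarily E and should give the 7,8-anti aldol with aldehyde 24. The precursors are far simpler: 19 has one stereocentre and 24 has none. The forward step must deliver the aldehyde to the ring face that carries the C12 oxygen.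

**19 ⇒ 16 ⇒ 15 (C10–Br).** Bromine followed by amine would also attack the C14=C15 alkene. Nucleophilic epoxidation of enone 15 to epoxy ketone 16, then bromide opening at C10 and dehydration, uses only reagents that select the electron-poor double bond. The sequence sits before the aldol because alkaline peroxide would cleave or dehydrate 27.

**15 ⇒ 14 (C9–C10, the key cut).** Opening the enone between the carbonyl carbon and the vinylic carbon gives the acyclic 4-alkynal 14. Against a C10=C11 or C8–C12 cut, this one delivers the ring directly at the enone oxidation level, creates no stereocentre, and leaves a precursor whose only stereocentre is C12. The forward reaction must favour the terminal alkyne over the 5,6-alkene and over decarbonylation.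

**14 ⇒ 13 ⇒ 12 ⇒ 11 (functional-group changes).** Aldehyde 14 comes from alcohol 13 by oxidation. The ethynyl group of 13 comes from lactol 12 by one-carbon homologation. Lactol 12, from lactone 11, holds C11 at the aldehyde level and C9 at the alcohol level, which is exactly the differentiation the two ends need.

**11 ⇒ 10 ⇒ 9 ⇒ 6 ⇒ 3 ⇒ 1 + 2 + 4 (C12–C13, and the source of C12).** The four carbons C11, C12, C8 and C9 with the C12 oxygen are those of malic acid. Alkylating the carbinol carbon of (S)-malic acid 1 with 1-bromooct-2-yne 4, through the pivalaldehyde (2) acetal 3, replaces hydrogen by C13 with retention and gives acid 6 with the (12S) configuration. Against a Sharpless epoxidation of a 2-substituted allylic alcohol, this takes the centre from the chiral pool through a crystalline intermediate. Reduction of the free carboxyl and translactonisation give lactone 9. Semihydrogenation to 10 is done here, before any terminal alkyne exists, and silylation gives 11.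

**24 ⇒ 23 ⇒ 22 ⇒ 20 (the arm).** Methyl hex-5-ynoate 20 is hydroxymethylated to 22, semihydrogenated to Z-allylic alcohol 23, and oxidised to the Z-enal 24 immediately before use.

## Roads not taken

**Alternative 1:** The cut is C10=C11. An open-chain diene, whose C8/C12 relationship comes from a Claisen rearrangement, is closed with (H2IMes)(PCy3)Cl2Ru=CHPh (the second-generation Grubbs catalyst) to the protected cyclopentene A1.
- Merits: five-ring metathesis is about the most dependable ring closure available. It tolerates allylic silyl ethers and a quaternary allylic carbon, and the sigmatropic chair fixes C8 against C12 before the ring exists.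
- Weak points: A1 has C9 as a silyl ether and both chains cut back to oxygenated stubs at C6 and C14. After the ring closure come an oxidation at C9, two Z-selective Wittig reactions with basic ylides (one next to the C7 oxygen and β to the future ketone), removal of a benzyl-type ether from the tertiary C12 oxygen, and the bromination. Four kinds of protecting group are involved.
- Comparison: this road is safer than the chosen plan in the ring-forming event and in the C8/C12 relay. Against that, the chosen plan closes the ring at the enone level, has the complete octenyl chain from step 4, brings the arm in one bond, uses one protecting group, and is much shorter.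

**Alternative 2:** The cut is C12–O. I2 with NaHCO3 activates a C11=C12 cyclopentene and the C6 carboxylate on the C8 arm attacks C12, giving the cis-fused iodo lactone A2.
- Merits: the tertiary C–O bond is delivered intramolecularly, so C12 follows C8 with complete fidelity through the cis ring fusion. The C11 iodide is placed for loss of hydrogen iodide toward C10.
- Weak points: the key step presupposes a cyclopentene that already carries C7, C8 and C9. It ties C6 up as a lactone carbonyl, which must later be reduced and olefinated with a basic ylide. C9 still needs oxidation, the alkyne chain is exposed to iodine, and the C7 ether must be exchanged for acetate on a β-oxy ketone.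
- Comparison: the relay to C12 is more certain than the facial selectivity the chosen plan needs at C8. The chosen plan takes C12 from malic acid with equal certainty, needs no late olefination, and is shorter.

**Alternative 3:** The cut is C8–C12. Rh2(OAc)4 turns a 2-diazo-1,3-diketone into a carbenoid at C8 that inserts into the C12–H bond of a chiral-pool silyl ether, giving the 2-acylcyclopentanone A3.
- Merits: 1,5 insertion into an oxygen-activated tertiary C–H bond with retention is a sound way to make the quaternary carbinol. The whole carbon skeleton, both chains included, is present after the key step, so this is the most convergent plan.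
- Weak points: in A3, C8 is a β-diketone carbon with no fixed configuration. The C7 ketone must be reduced selectively beside the C9 ketone while C7 and C8 are set together. The ring is saturated at C10–C11 and needs regioselective dehydrogenation before bromination. The ynone can also intercept the carbenoid.
- Comparison: this road is better in convergency. The chosen plan sets against it a ring that arrives with its unsaturation in place, and C7/C8 made together under kinetic control instead of being recovered from a diketone.

Key step: step 9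

## Route

Remark: C10 and C11 of 16, 17 and 18 and the anomeric carbon of 12 are mixtures and are written without descriptors, since none of these centres survives (they become sp2 in 19 and 13).

Step 1
Reactants: 1 (S)-malic acid; 2 pivalaldehyde
Product: 3 2-[(2S,4S)-2-tert-butyl-5-oxo-1,3-dioxolan-4-yl]acetic acid (cis isomer)
Conditions: p-TsOH (cat.), H2SO4 (cat.), pentane, reflux, water separator; crystallisation
Reagents that add atoms: none
Why: Acid-catalysed acetalisation of the α-hydroxy acid unit gives the five-membered dioxolanone, and the cis isomer is the thermodynamic product and crystallises. The configuration of 1 at the future C12 is untouched.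

Step 2
Reactants: 3 2-[(2S,4S)-2-tert-butyl-5-oxo-1,3-dioxolan-4-yl]acetic acid; 4 1-bromooct-2-yne
Product: 6 2-[(2S,4S)-2-tert-butyl-4-(oct-2-yn-1-yl)-5-oxo-1,3-dioxolan-4-yl]acetic acid, via dilithium enolate carboxylate 5 (not isolated)
Conditions: LiN(SiMe3)2 (2.2 equiv), THF, −78 °C; then 4, −78 → −20 °C; aq. HCl work-up
Reagents that add atoms: none
Why: Enolate alkylation with self-regeneration of the stereocentre: the lactone enolate of 5 is planar at C12 and the acetal tert-butyl group blocks one face. The propargylic bromide therefore enters trans to it and takes the place of the original hydrogen (retention), giving (12S).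

Step 3
Reactants: 6 2-[(2S,4S)-2-tert-butyl-4-(oct-2-yn-1-yl)-5-oxo-1,3-dioxolan-4-yl]acetic acid
Product: 9 (3S)-3-hydroxy-3-(oct-2-yn-1-yl)oxolan-2-one, via isobutyl carbonic mixed anhydride 7 (not isolated), via 2-hydroxyethyl dioxolanone 8 (not isolated)
Conditions: i-BuOCOCl, N-methylmorpholine, THF, −15 °C; NaBH4, H2O, −15 → 0 °C; then p-TsOH (cat.), CH2Cl2, rt
Reagents that add atoms: none
Why: Mixed-anhydride activation and borohydride reduction reduce only the free carboxyl (C9), and no borane is present to hydroborate the alkyne. Acid-catalysed translactonisation of 8 onto the five-membered lactone expels pivalaldehyde and leaves C11 as the lactone carbonyl; C12 is not involved.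

Step 4
Reactants: 9 (3S)-3-hydroxy-3-(oct-2-yn-1-yl)oxolan-2-one
Product: 10 (3S)-3-hydroxy-3-[(2Z)-oct-2-en-1-yl]oxolan-2-one
Conditions: H2 (1 atm), Pd/CaCO3 poisoned with Pb(OAc)2 (Lindlar catalyst), quinoline, EtOAc, rt
Reagents that add atoms: none
Why: Lindlar semihydrogenation; syn delivery of hydrogen on the poisoned surface gives the Z-C14=C15 alkene. It is done while this is the only alkyne in the molecule.

Step 5
Reactants: 10 (3S)-3-hydroxy-3-[(2Z)-oct-2-en-1-yl]oxolan-2-one
Product: 11 (3S)-3-[(2Z)-oct-2-en-1-yl]-3-(triethylsilyloxy)oxolan-2-one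
Conditions: Et3SiOTf, 2,6-lutidine, CH2Cl2, −78 → 0 °C
Reagents that add atoms: triethylsilyl trifluoromethanesulfonate, CC[Si](CC)(CC)OS(=O)(=O)C(F)(F)F
Why: Silylation of a hindered tertiary alcohol with a silyl triflate and a non-nucleophilic base. The triethylsilyl ether withstands hydride, carbonate, rhodium and boron enolate chemistry and comes off with fluoride at the end.

Step 6
Reactants: 11 (3S)-3-[(2Z)-oct-2-en-1-yl]-3-(triethylsilyloxy)oxolan-2-one
Product: 12 (3S)-3-[(2Z)-oct-2-en-1-yl]-3-(triethylsilyloxy)oxolan-2-ol (anomer mixture)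
Conditions: i-Bu2AlH, CH2Cl2, −78 °C; aq. KNaC4H4O6
Reagents that add atoms: none
Why: Partial reduction of a lactone to the lactol; the tetrahedral aluminium hemiacetal is stable at −78 °C and is released only on work-up.

Step 7
Reactants: 12 (3S)-3-[(2Z)-oct-2-en-1-yl]-3-(triethylsilyloxy)oxolan-2-ol
Product: 13 (3S,5Z)-3-ethynyl-3-(triethylsilyloxy)undec-5-en-1-ol
Conditions: dimethyl (1-diazo-2-oxopropyl)phosphonate, K2CO3, MeOH, 0 °C → rt
Reagents that add atoms: dimethyl (1-diazo-2-oxopropyl)phosphonate, COP(=O)(OC)C(=[N+]=[N-])C(C)=O
Why: Ohira–Bestmann homologation of the open hydroxy aldehyde form of the lactol; C11 becomes the inner and the new carbon (C10) the terminal alkyne carbon. C12 has no hydrogen, so nothing can epimerise.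

Step 8
Reactants: 13 (3S,5Z)-3-ethynyl-3-(triethylsilyloxy)undec-5-en-1-ol
Product: 14 (3S,5Z)-3-ethynyl-3-(triethylsilyloxy)undec-5-enal
Conditions: Dess–Martin periodinane, NaHCO3, CH2Cl2, 0 °C → rt
Reagents that add atoms: none
Why: Dess–Martin oxidation of the primary alcohol under buffered conditions gives the C9 aldehyde. There is no epimerisable centre, and the β-silyloxy aldehyde is used promptly.

Step 9
Reactants: 14 (3S,5Z)-3-ethynyl-3-(triethylsilyloxy)undec-5-enal
Product: 15 (4S)-4-[(2Z)-oct-2-en-1-yl]-4-(triethylsilyloxy)cyclopent-2-en-1-one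
Conditions: [Rh(dppe)]2(BF4)2 (5 mol %, from [Rh(nbd)(dppe)]BF4 and H2), degassed acetone, 25 °C
Reagents that add atoms: none
Why: Monovalent rhodium inserts into the C9 aldehyde C–H bond to give an acyl hydrido trivalent rhodium species that binds the ethynyl group; hydride goes to C11 and rhodium to C10. The alkenyl rhodium formed has the metal trans to C12 and cannot close, so it isomerises through an η2-vinyl form until rhodium is cis to C12, and the six-membered acyl alkenyl rhodacycle forms C9–C10 by reductive elimination, a net trans hydroacylation. The single ring closes in the 5-endo-dig mode. The closest known reaction type is the cyclisation of 4-alkynals to cyclopent-2-enones with the same cationic rhodium dppe catalyst, which includes 3-alkoxy-4-alkynals with a fully substituted C3; the terminal alkyne C–H is the one feature outside that precedent, though terminal alkynes are routine partners of such catalysts in intermolecular hydroacylation. No stereocentre is formed, and C12 has no hydrogen to lose. The step needs chemoselectivity for C10≡C11 over the C14=C15 alkene and over decarbonylation: the alkyne is the only unsaturation 4,5 to C9, the Z-alkene is 5,6 and would need a slower alkene closure, and the geminal substitution at C12 with the chelating diphosphine favours cyclisation over loss of CO. The conditions are neutral, so the silyl ether stays.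

Step 10
Reactants: 15 (4S)-4-[(2Z)-oct-2-en-1-yl]-4-(triethylsilyloxy)cyclopent-2-en-1-one
Product: 16 (4S)-4-[(2Z)-oct-2-en-1-yl]-4-(triethylsilyloxy)-6-oxabicyclo[3.1.0]hexan-2-one (both epoxide faces)
Conditions: t-BuOOH, DBU, CH2Cl2, 0 °C → rt
Reagents that add atoms: tert-butyl hydroperoxide, CC(C)(C)OO
Why: Weitz–Scheffer nucleophilic epoxidation (conjugate addition of the peroxide anion, then ring closure) touches only the electron-poor C10=C11 bond and leaves the Z-alkene. Enolisation toward C8 is harmless because loss of the C12 oxygen would give a cyclopentadienone; the epoxide face is of no consequence.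

Step 11
Reactants: 16 (4S)-4-[(2Z)-oct-2-en-1-yl]-4-(triethylsilyloxy)-6-oxabicyclo[3.1.0]hexan-2-one
Product: 19 (4S)-2-bromo-4-[(2Z)-oct-2-en-1-yl]-4-(triethylsilyloxy)cyclopent-2-en-1-one, via bromohydrin 17 (not isolated), via bromo mesylate 18 (not isolated)
Conditions: MgBr2·OEt2, Et2O/CH2Cl2, −20 → 0 °C; aqueous work-up; then MsCl, Et3N, CH2Cl2, 0 °C
Reagents that add atoms: magnesium bromide, [Mg+2].[Br-].[Br-]
Why: MgBr2 chelates the ketone and epoxide oxygens and bromide opens the epoxide by SN2 at C10 (α to the carbonyl; C11 is neopentyl). Mesylation and E1cB elimination through the C10 enolate restore C10=C11 with bromine on C10. This is the known epoxy ketone to α-halo enone sequence and uses no electrophilic bromine, so the Z-alkene is safe.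

Step 12
Reactants: 20 methyl hex-5-ynoate
Product: 22 methyl 7-hydroxyhept-5-ynoate, via chloromagnesium acetylide 21 (not isolated)
Conditions: i-PrMgCl·LiCl, THF, −20 °C; (CH2O)n, −20 °C → rt
Reagents that add atoms: paraformaldehyde (as formaldehyde), C=O
Why: Deprotonation of the terminal alkyne by the Grignard reagent is faster at low temperature than addition to the methyl ester. The magnesium acetylide, itself a poor nucleophile toward esters, adds to formaldehyde to install C7.

Step 13
Reactants: 22 methyl 7-hydroxyhept-5-ynoate
Product: 23 methyl (5Z)-7-hydroxyhept-5-enoate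
Conditions: H2 (1 atm), Pd/CaCO3 poisoned with Pb(OAc)2 (Lindlar catalyst), quinoline, EtOAc, rt
Reagents that add atoms: none
Why: Lindlar semihydrogenation of the only alkyne gives the Z-C5=C6 alkene by syn addition of hydrogen.

Step 14
Reactants: 23 methyl (5Z)-7-hydroxyhept-5-enoate
Product: 24 methyl (5Z)-7-oxohept-5-enoate
Conditions: Dess–Martin periodinane, NaHCO3, CH2Cl2, 0 °C; used at once
Reagents that add atoms: none
Why: Buffered Dess–Martin oxidation of the allylic alcohol at low temperature keeps the Z geometry of the enal, which is not stored.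

Step 15
Reactants: 19 (4S)-2-bromo-4-[(2Z)-oct-2-en-1-yl]-4-(triethylsilyloxy)cyclopent-2-en-1-one; 24 methyl (5Z)-7-oxohept-5-enoate
Product: 27 methyl (5Z,7S)-7-[(1R,5S)-3-bromo-5-[(2Z)-oct-2-en-1-yl]-2-oxo-5-(triethylsilyloxy)cyclopent-3-en-1-yl]-7-hydroxyhept-5-enoate, via dicyclohexylboron dienolate 25 (not isolated), via dicyclohexylboron aldolate 26 (not isolated)
Conditions: (c-C6H11)2BCl, Et3N, Et2O, −78 → 0 °C; 24, −78 → −20 °C; pH 7 buffer, MeOH, 30% H2O2, 0 °C
Reagents that add atoms: none
Why: Boron-mediated aldol addition: the cyclic enolate can only form toward C8 and is necessarily E, and the chair Zimmerman–Traxler transition state should give the 7,8-anti adduct. The aldehyde should approach C8 on the ring face that carries the C12 oxygen, anti to the C13 methylene (smaller first atom, and attack anti to the better σ-donor C–C bond). That places the arm cis to the silyloxy group (8R), and with anti addition gives (7S).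

Step 16
Reactants: 27 methyl (5Z,7S)-7-[(1R,5S)-3-bromo-5-[(2Z)-oct-2-en-1-yl]-2-oxo-5-(triethylsilyloxy)cyclopent-3-en-1-yl]-7-hydroxyhept-5-enoate
Product: 28 methyl (5Z,7S)-7-acetoxy-7-[(1R,5S)-3-bromo-5-[(2Z)-oct-2-en-1-yl]-2-oxo-5-(triethylsilyloxy)cyclopent-3-en-1-yl]hept-5-enoate
Conditions: Ac2O, pyridine, DMAP (cat.), CH2Cl2, 0 °C
Reagents that add atoms: acetic anhydride, CC(=O)OC(C)=O
Why: Acylation of the only free hydroxyl (the tertiary oxygen is silylated). Low temperature and short contact with the weak base are meant to outrun E1cB loss of the new acetate; no stereocentre is touched.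

Step 17
Reactants: 28 methyl (5Z,7S)-7-acetoxy-7-[(1R,5S)-3-bromo-5-[(2Z)-oct-2-en-1-yl]-2-oxo-5-(triethylsilyloxy)cyclopent-3-en-1-yl]hept-5-enoate
Product: 29 methyl (5Z,7S)-7-acetoxy-7-[(1R,5S)-3-bromo-5-hydroxy-5-[(2Z)-oct-2-en-1-yl]-2-oxocyclopent-3-en-1-yl]hept-5-enoate
Conditions: HF·pyridine, pyridine, THF, 0 °C
Reagents that add atoms: none
Why: Fluoride cleavage of the triethylsilyl ether under buffered, weakly acidic conditions. The acetate, the ester, the bromo enone and both Z-alkenes are inert to it, and no base is present to eliminate the β-acetate.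

## Compound list

1 | (S)-malic acid | O[C@@H](CC(=O)O)C(=O)O | starting material
2 | pivalaldehyde | CC(C)(C)C=O | starting material
3 | 2-[(2S,4S)-2-tert-butyl-5-oxo-1,3-dioxolan-4-yl]acetic acid | CC(C)(C)[C@H]1O[C@@H](CC(=O)O)C(=O)O1 | intermediate
4 | 1-bromooct-2-yne | CCCCCC#CCBr | starting material
5 | dilithium enolate carboxylate of 3 | CC(C)(C)[C@H]1OC(CC([O-])=O)=C([O-])O1.[Li+].[Li+] | intermediate
6 | 2-[(2S,4S)-2-tert-butyl-4-(oct-2-yn-1-yl)-5-oxo-1,3-dioxolan-4-yl]acetic acid | CC(C)(C)[C@H]1O[C@](CC(=O)O)(CC#CCCCCC)C(=O)O1 | intermediate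
7 | isobutyl carbonic mixed anhydride of 6 | CC(C)(C)[C@H]1O[C@](CC(=O)OC(=O)OCC(C)C)(CC#CCCCCC)C(=O)O1 | intermediate
8 | (2S,5S)-2-tert-butyl-5-(2-hydroxyethyl)-5-(oct-2-yn-1-yl)-1,3-dioxolan-4-one | CC(C)(C)[C@H]1O[C@](CCO)(CC#CCCCCC)C(=O)O1 | intermediate
9 | (3S)-3-hydroxy-3-(oct-2-yn-1-yl)oxolan-2-one | CCCCCC#CC[C@]1(O)CCOC1=O | intermediate
10 | (3S)-3-hydroxy-3-[(2Z)-oct-2-en-1-yl]oxolan-2-one | CCCCC/C=C\C[C@]1(O)CCOC1=O | intermediate
11 | (3S)-3-[(2Z)-oct-2-en-1-yl]-3-(triethylsilyloxy)oxolan-2-one | CCCCC/C=C\C[C@]1(O[Si](CC)(CC)CC)CCOC1=O | intermediate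
12 | (3S)-3-[(2Z)-oct-2-en-1-yl]-3-(triethylsilyloxy)oxolan-2-ol, anomer mixture | CCCCC/C=C\C[C@]1(O[Si](CC)(CC)CC)CCOC1O | intermediate
13 | (3S,5Z)-3-ethynyl-3-(triethylsilyloxy)undec-5-en-1-ol | CCCCC/C=C\C[C@@](O[Si](CC)(CC)CC)(C#C)CCO | intermediate
14 | (3S,5Z)-3-ethynyl-3-(triethylsilyloxy)undec-5-enal | CCCCC/C=C\C[C@@](O[Si](CC)(CC)CC)(C#C)CC=O | intermediate
15 | (4S)-4-[(2Z)-oct-2-en-1-yl]-4-(triethylsilyloxy)cyclopent-2-en-1-one | CCCCC/C=C\C[C@@]1(O[Si](CC)(CC)CC)C=CC(=O)C1 | intermediate
16 | (4S)-4-[(2Z)-oct-2-en-1-yl]-4-(triethylsilyloxy)-6-oxabicyclo[3.1.0]hexan-2-one, both epoxide faces | CCCCC/C=C\C[C@]1(O[Si](CC)(CC)CC)CC(=O)C2OC12 | intermediate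
17 | (4S)-2-bromo-3-hydroxy-4-[(2Z)-oct-2-en-1-yl]-4-(triethylsilyloxy)cyclopentan-1-one | CCCCC/C=C\C[C@]1(O[Si](CC)(CC)CC)CC(=O)C(Br)C1O | intermediate
18 | (4S)-2-bromo-3-(methanesulfonyloxy)-4-[(2Z)-oct-2-en-1-yl]-4-(triethylsilyloxy)cyclopentan-1-one | CCCCC/C=C\C[C@]1(O[Si](CC)(CC)CC)CC(=O)C(Br)C1OS(C)(=O)=O | intermediate
19 | (4S)-2-bromo-4-[(2Z)-oct-2-en-1-yl]-4-(triethylsilyloxy)cyclopent-2-en-1-one | CCCCC/C=C\C[C@@]1(O[Si](CC)(CC)CC)C=C(Br)C(=O)C1 | intermediate
20 | methyl hex-5-ynoate | C#CCCCC(=O)OC | starting material
21 | chloromagnesium acetylide of 20 | COC(=O)CCCC#C[Mg]Cl | intermediate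
22 | methyl 7-hydroxyhept-5-ynoate | OCC#CCCCC(=O)OC | intermediate
23 | methyl (5Z)-7-hydroxyhept-5-enoate | OC/C=C\CCCC(=O)OC | intermediate
24 | methyl (5Z)-7-oxohept-5-enoate | O=C/C=C\CCCC(=O)OC | intermediate
25 | dicyclohexylboron dienolate of 19 | CCCCC/C=C\C[C@@]1(O[Si](CC)(CC)CC)C=C(Br)C(OB(C2CCCCC2)C2CCCCC2)=C1 | intermediate
26 | dicyclohexylboron aldolate of 27 | CCCCC/C=C\C[C@@]1(O[Si](CC)(CC)CC)C=C(Br)C(=O)[C@@H]1[C@H](/C=C\CCCC(=O)OC)OB(C1CCCCC1)C1CCCCC1 | intermediate
27 | methyl (5Z,7S)-7-[(1R,5S)-3-bromo-5-[(2Z)-oct-2-en-1-yl]-2-oxo-5-(triethylsilyloxy)cyclopent-3-en-1-yl]-7-hydroxyhept-5-enoate | CCCCC/C=C\C[C@@]1(O[Si](CC)(CC)CC)C=C(Br)C(=O)[C@@H]1[C@H](/C=C\CCCC(=O)OC)O | intermediate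
28 | methyl (5Z,7S)-7-acetoxy-7-[(1R,5S)-3-bromo-5-[(2Z)-oct-2-en-1-yl]-2-oxo-5-(triethylsilyloxy)cyclopent-3-en-1-yl]hept-5-enoate | CCCCC/C=C\C[C@@]1(O[Si](CC)(CC)CC)C=C(Br)C(=O)[C@@H]1[C@H](/C=C\CCCC(=O)OC)OC(C)=O | intermediate
29 | methyl (5Z,7S)-7-acetoxy-7-[(1R,5S)-3-bromo-5-hydroxy-5-[(2Z)-oct-2-en-1-yl]-2-oxocyclopent-3-en-1-yl]hept-5-enoate | CCCCC/C=C\C[C@@]1(O)C=C(Br)C(=O)[C@@H]1[C@H](/C=C\CCCC(=O)OC)OC(C)=O | target

## Count and risks

Total: 17 steps. Longest linear sequence: 14 steps (steps 1–11 and 15–17, from (S)-malic acid). The aldehyde branch is steps 12–14.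

**Step 9 (key step).** The terminal alkyne may be diverted before the alkenyl rhodium can isomerise and close, by C–H activation to alkynyl or vinylidene rhodium species and oligomerisation, or the acyl hydride may decarbonylate. Terminal alkynes bind cationic rhodium strongly and lie outside the intramolecular precedent. The fallback sets out from lactol 12 and makes the same C9–C10 bond by a chromium-mediated addition. A Stork–Zhao olefination (Ph3P=CHI from the iodomethylphosphonium iodide and NaN(SiMe3)2) should give (3S,5Z)-3-[(Z)-2-iodoethenyl]-3-(triethylsilyloxy)undec-5-en-1-ol F1. Dess–Martin oxidation gives (3S,5Z)-3-[(Z)-2-iodoethenyl]-3-(triethylsilyloxy)undec-5-enal F2. An intramolecular Nozaki–Hiyama–Kishi reaction (CrCl2, catalytic NiCl2, DMF) closes it to (4S)-4-[(2Z)-oct-2-en-1-yl]-4-(triethylsilyloxy)cyclopent-2-en-1-ol F3, and oxidation of the allylic alcohol (MnO2) returns to 15.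

**Step 15.** Facial selectivity at C8 may be poor (approach on the octenyl face), or the anti preference may erode through a boat transition state. The two C12 substituents are of similar size and the Z-enal is slim. Amine-induced Z to E isomerisation of 24 is a further hazard. The fallback sets out from 19 and replaces the closed boron transition state by a catalyst-controlled open one. Me3SiOTf and Et3N should give the silyl dienol ether (5S)-3-bromo-5-[(2Z)-oct-2-en-1-yl]-5-(triethylsilyloxy)-2-(trimethylsilyloxy)cyclopenta-1,3-diene F4. A Mukaiyama-type aldol addition to 24, promoted by SiCl4 with a chiral bisphosphoramide Lewis base, is anti-selective for cyclic enol ethers with conjugated aldehydes and fixes the aldehyde face from the catalyst. It returns to 27.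

**Step 11.** The Lewis acid may rearrange the epoxy ketone instead of opening it, or the mesylation of the hindered C11 hydroxyl may be slow, so that the bromohydrin suffers retro-aldol cleavage. The fallback sets out from 16 and uses a protic one-flask opening and dehydration that gives up the silyl ether. Aqueous HBr in acetone at 0 °C should give (4S)-2-bromo-4-hydroxy-4-[(2Z)-oct-2-en-1-yl]cyclopent-2-en-1-one F5, which is resilylated (Et3SiOTf, 2,6-lutidine) to return to 19.

**Step 7.** The hindered lactol may open slowly, and the triethylsilyl group may migrate from the tertiary oxygen to the primary alkoxide (a 1,5 oxygen-to-oxygen shift) in methanolic carbonate. The fallback sets out from 10 and postpones silylation. i-Bu2AlH gives (3S)-3-[(2Z)-oct-2-en-1-yl]oxolane-2,3-diol F6, and Ohira–Bestmann homologation gives (3S,5Z)-3-ethynylundec-5-ene-1,3-diol F7. Double silylation (Et3SiOTf, 2,6-lutidine) gives (3S,5Z)-3-ethynyl-1,3-bis(triethylsilyloxy)undec-5-ene F8. Swern oxidation, which converts a primary triethylsilyl ether directly into the aldehyde and leaves the tertiary one, returns to 14.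

**Step 16.** The new β-acetoxy ketone may lose acetic acid by E1cB under pyridine and DMAP, giving the cross-conjugated dienone. The fallback sets out from 19 and acylates the aldolate in the flask, so that the free aldol and the amine base are avoided. LiN(i-Pr)2 in THF at −78 °C gives the lithium dienolate of 19 F9. Addition of 24 gives the lithium aldolate of 27 F10, which is trapped with Ac2O at −78 °C before work-up to return to 28.

## Further compounds

F1 | step 9 | (3S,5Z)-3-[(Z)-2-iodoethenyl]-3-(triethylsilyloxy)undec-5-en-1-ol | CCCCC/C=C\C[C@@](O[Si](CC)(CC)CC)(/C=C\I)CCO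
F2 | step 9 | (3S,5Z)-3-[(Z)-2-iodoethenyl]-3-(triethylsilyloxy)undec-5-enal | CCCCC/C=C\C[C@@](O[Si](CC)(CC)CC)(/C=C\I)CC=O
F3 | step 9 | (4S)-4-[(2Z)-oct-2-en-1-yl]-4-(triethylsilyloxy)cyclopent-2-en-1-ol, both C1 epimers | CCCCC/C=C\C[C@@]1(O[Si](CC)(CC)CC)C=CC(O)C1
F4 | step 15 | (5S)-3-bromo-5-[(2Z)-oct-2-en-1-yl]-5-(triethylsilyloxy)-2-(trimethylsilyloxy)cyclopenta-1,3-diene | CCCCC/C=C\C[C@@]1(O[Si](CC)(CC)CC)C=C(Br)C(O[Si](C)(C)C)=C1
F5 | step 11 | (4S)-2-bromo-4-hydroxy-4-[(2Z)-oct-2-en-1-yl]cyclopent-2-en-1-one | CCCCC/C=C\C[C@@]1(O)C=C(Br)C(=O)C1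
F6 | step 7 | (3S)-3-[(2Z)-oct-2-en-1-yl]oxolane-2,3-diol, anomer mixture | CCCCC/C=C\C[C@]1(O)CCOC1O
F7 | step 7 | (3S,5Z)-3-ethynylundec-5-ene-1,3-diol | CCCCC/C=C\C[C@@](O)(C#C)CCO
F8 | step 7 | (3S,5Z)-3-ethynyl-1,3-bis(triethylsilyloxy)undec-5-ene | CCCCC/C=C\C[C@@](O[Si](CC)(CC)CC)(C#C)CCO[Si](CC)(CC)CC
F9 | step 16 | lithium dienolate of 19 | CCCCC/C=C\C[C@@]1(O[Si](CC)(CC)CC)C=C(Br)C(O[Li])=C1
F10 | step 16 | lithium aldolate of 27 | CCCCC/C=C\C[C@@]1(O[Si](CC)(CC)CC)C=C(Br)C(=O)[C@@H]1[C@H](/C=C\CCCC(=O)OC)O[Li]
A1 | alternative 1 | 3-[2-(tert-butyldiphenylsilyloxy)ethyl]-4-[1-(tert-butyldimethylsilyloxy)-2-(4-methoxybenzyloxy)ethyl]-3-(4-methoxybenzyloxy)-5-(triethylsilyloxy)cyclopent-1-ene | CC(C)(C)[Si](c1ccccc1)(c1ccccc1)OCC[C@@]1(OCc2ccc(OC)cc2)C=C[C@@H](O[Si](CC)(CC)CC)[C@@H]1[C@@H](O[Si](C)(C)C(C)(C)C)COCc1ccc(OC)cc1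
A2 | alternative 2 | 6-iodo-6a-(oct-2-ynyl)-3-(4-methoxybenzyloxy)-4-(tert-butyldimethylsilyloxy)hexahydrocyclopenta[b]furan-2-one | CCCCCC#CC[C@]12OC(=O)[C@H](OCc3ccc(OC)cc3)[C@H]1[C@H](O[Si](C)(C)C(C)(C)C)C[C@@H]2I
A3 | alternative 3 | methyl 7-[2-(tert-butyldimethylsilyloxy)-2-(oct-2-ynyl)-5-oxocyclopentyl]-7-oxohept-5-ynoate | CCCCCC#CC[C@@]1(O[Si](C)(C)C(C)(C)C)CCC(=O)[C@@H]1C(=O)C#CCCCC(=O)OC
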